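**Strategy.** Ring A (C1–C5, C10; labdane numbering) is made last, by forming C2–C3. Ring B is built first from 2-methylcyclohexenone: one CBS-set carbinol is relayed by Johnson–Claisen rearrangement (C5), cuprate addition (C10), equilibration (C9) and allylic-strain-controlled ester alkylation (C4). The key step is an iodine–lithium exchange-initiated cycloacylation: the C2 carbanion on the C10 ethyl arm attacks the C3 ester, which cannot enolise because C4 is fully substituted, and closes ring A as the trans-decalin 3-ketone. It exploits the trans-diequatorial C10–C1 and C5–C4 arms on ring B. The locked chair then directs hydride to the equatorial C3–O; a 3-furylethyl group masks the (Z)-enediol side chain.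

Key step: step 9

Remark: positions are given in labdane numbering (C1–C20) throughout; the (S)-oxazaborolidine is assumed to give (R)-2 by the usual model (alkenyl side as the large group), otherwise its enantiomer is used.

**Route**

Step 1
Reactants: 1 2-methylcyclohex-2-en-1-one
Product: 2 (1R)-2-methylcyclohex-2-en-1-ol
Conditions: (S)-Me-CBS (10 mol %), BH3·SMe2, THF, −20 °C; MeOH, then aqueous work-up
Reagents that add atoms: none
Why: Corey–Bakshi–Shibata reduction: the oxazaborolidine–borane complex should deliver hydride to one carbonyl face, setting the only reagent-controlled stereocenter (R), whose chirality is transferred in step 2.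

Step 2
Reactants: 2 (1R)-2-methylcyclohex-2-en-1-ol
Product: 5 ethyl 2-[(1R)-2-methylcyclohex-2-en-1-yl]propanoate (both C4 epimers), via mixed orthoester 3 (not isolated), via ketene acetal 4 (not isolated)
Conditions: EtC(OEt)3 (5 equiv), EtCO2H (cat.), 140 °C, EtOH distilled off
Reagents that add atoms: triethyl orthopropionate CCC(OCC)(OCC)OCC
Why: Johnson–Claisen rearrangement: the suprafacial [3,3] shift of ketene acetal 4 should transfer the C–O chirality of 2 to the new C5–C4 bond (C5 R in 5), while the α-methyl centre C4 stays a mixture because it is re-made in step 7.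

Step 3
Reactants: 5 ethyl 2-[(1R)-2-methylcyclohex-2-en-1-yl]propanoate
Product: 6 ethyl 2-[(1R)-2-methyl-4-oxocyclohex-2-en-1-yl]propanoate (both C4 epimers)
Conditions: Rh2(cap)4 (1 mol %), t-BuOOH (aq., 5 equiv), K2CO3, CH2Cl2, rt
Reagents that add atoms: tert-butyl hydroperoxide CC(C)(C)OO
Why: Rhodium-catalysed allylic oxidation with t-BuOOH: the ring CH2 next to the CH= terminus of the trisubstituted alkene (C8) is the most accessible allylic position and should be oxidised to the enone, as C7 is in Δ5-steroids, without touching C5.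

Step 4
Reactants: 7 2-(furan-3-yl)ethan-1-ol
Product: 8 3-(2-iodoethyl)furan
Conditions: I2, PPh3, imidazole, CH2Cl2, 0 °C
Reagents that add atoms: iodine II
Why: Appel-type iodination of a primary alcohol by SN2 displacement of the alkoxyphosphonium ion.

Step 5
Reactants: 6 ethyl 2-[(1R)-2-methyl-4-oxocyclohex-2-en-1-yl]propanoate; 8 3-(2-iodoethyl)furan
Product: 10 ethyl 2-[(1R,2R,3S)-2-ethenyl-3-[2-(furan-3-yl)ethyl]-2-methyl-4-oxocyclohexyl]propanoate (both C4 epimers), via lithium enolate 9 (not isolated)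
Conditions: (CH2=CH)2CuLi (from vinyllithium, CuI), THF, −78 → −30 °C; HMPA, 8 (3 equiv), −30 °C → rt; NH4Cl (aq.); crude: NaOEt (0.2 equiv), EtOH, rt
Reagents that add atoms: vinyllithium [Li]C=C
Why: Cuprate conjugate addition with regiospecific enolate alkylation (three-component coupling): vinyl should add to C10 anti to the C5 substituent (quaternary C10, 1,2-trans), enolate 9 is alkylated at C9 by 8, and ethoxide then equilibrates C9 through the enolate to the equatorial epimer (chain trans to vinyl).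

Step 6
Reactants: 10 ethyl 2-[(1R,2R,3S)-2-ethenyl-3-[2-(furan-3-yl)ethyl]-2-methyl-4-oxocyclohexyl]propanoate
Product: 11 ethyl 2-[(1R,2R,3R)-2-ethenyl-3-[2-(furan-3-yl)ethyl]-2-methyl-4-methylidenecyclohexyl]propanoate (both C4 epimers)
Conditions: Ph3PCH3Br, KOtBu, THF, 0 °C (ylide pre-formed); then 10, 0 °C → rt
Reagents that add atoms: methyltriphenylphosphonium bromide [Br-].C[P+](c1ccccc1)(c1ccccc1)c1ccccc1
Why: Wittig methylenation of the C8 ketone; no stereocenter is formed, and the equilibrated C9 configuration is frozen because C8 is no longer a carbonyl.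

Step 7
Reactants: 11 ethyl 2-[(1R,2R,3R)-2-ethenyl-3-[2-(furan-3-yl)ethyl]-2-methyl-4-methylidenecyclohexyl]propanoate
Product: 13 ethyl (2S)-2-[(1S,2S,3R)-2-ethenyl-3-[2-(furan-3-yl)ethyl]-2-methyl-4-methylidenecyclohexyl]-2-methyl-3-{[tri(propan-2-yl)silyl]oxy}propanoate, via lithium ester enolate 12 (not isolated)
Conditions: LDA, THF–DMPU, −78 → −40 °C; iPr3SiOCH2Cl, −78 → 0 °C
Reagents that add atoms: (chloromethoxy)tri(propan-2-yl)silane ClCO[Si](C(C)C)(C(C)C)C(C)C
Why: Alkylation of a lithium ester enolate with an α-chloro ether (hydroxymethylation): 1,3-allylic strain should hold C5–H in the enolate plane so that the electrophile enters anti to the quaternary C10, giving the C4 configuration (2S) that places CH3 axial and CH2OSi equatorial after ring closure.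

Step 8
Reactants: 13 ethyl (2S)-2-[(1S,2S,3R)-2-ethenyl-3-[2-(furan-3-yl)ethyl]-2-methyl-4-methylidenecyclohexyl]-2-methyl-3-{[tri(propan-2-yl)silyl]oxy}propanoate
Product: 15 ethyl (2S)-2-[(1S,2S,3R)-3-[2-(furan-3-yl)ethyl]-2-(2-iodoethyl)-2-methyl-4-methylidenecyclohexyl]-2-methyl-3-{[tri(propan-2-yl)silyl]oxy}propanoate, via alkylzirconocene chloride 14 (not isolated)
Conditions: Cp2Zr(H)Cl (1.5 equiv), THF, rt, short reaction time; I2, 0 °C
Reagents that add atoms: iodine II
Why: Schwartz hydrozirconation–iodination: Zr–H should add anti-Markovnikov to the monosubstituted vinyl group faster than to the 1,1-disubstituted C8 methylene or the hindered ester, and iodinolysis of the C2–Zr bond of 14 gives the primary iodide without touching any stereocenter.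

Step 9
Reactants: 15 ethyl (2S)-2-[(1S,2S,3R)-3-[2-(furan-3-yl)ethyl]-2-(2-iodoethyl)-2-methyl-4-methylidenecyclohexyl]-2-methyl-3-{[tri(propan-2-yl)silyl]oxy}propanoate
Product: 18 (1S,4aS,5R,8aS)-5-[2-(furan-3-yl)ethyl]-1,4a-dimethyl-6-methylidene-1-({[tri(propan-2-yl)silyl]oxy}methyl)octahydronaphthalen-2(1H)-one, via alkyllithium 16 (not isolated), via lithium hemiketal 17 (not isolated)
Conditions: t-BuLi (2.1 equiv), Et2O–pentane, −78 → −20 °C; NH4Cl (aq.)
Reagents that add atoms: none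
Why: Iodine–lithium exchange at C2 is much faster than addition of tert-butyllithium to the neopentyl ester, and the primary carbanion 16 then adds to the C3 ester carbonyl to give the tetrahedral lithium hemiketal 17, which releases the ketone on work-up. The closest known reaction type is the halogen–metal exchange-initiated cycloacylation of ω-iodo esters (a Parham-type anionic cyclisation). Ring A (C1, C2, C3, C4, C5, C10) is closed in the 6-exo-trig mode by the new C2–C3 bond. No stereocenter is created, but the closure fixes ring A as a chair trans-fused to ring B, with the C4 methyl axial and syn to the C10 methyl and C19 equatorial, the arrangement that directs the C3 reduction in step 10. The step needs chemoselectivity (exchange and 1,2-addition in preference to double addition, furan metalation or carbolithiation of the C8 methylene), which the fully substituted C4 (no α-hydrogen), the low temperature, the exact stoichiometry and the persistence of 17 until work-up should secure. The C10–C1 and C5–C4 arms are trans-diequatorial on ring B, so the six-membered transition state should be free of strain.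

Step 10
Reactants: 18 (1S,4aS,5R,8aS)-5-[2-(furan-3-yl)ethyl]-1,4a-dimethyl-6-methylidene-1-({[tri(propan-2-yl)silyl]oxy}methyl)octahydronaphthalen-2(1H)-one
Product: 19 (1S,2R,4aS,5R,8aS)-5-[2-(furan-3-yl)ethyl]-1,4a-dimethyl-6-methylidene-1-({[tri(propan-2-yl)silyl]oxy}methyl)decahydronaphthalen-2-ol
Conditions: NaBH4, MeOH–THF, 0 °C
Reagents that add atoms: none
Why: Borohydride reduction of a cyclohexanone: hydride should attack C3 along the axial trajectory on the face anti to the axial C4 and C10 methyl groups, giving the equatorial (3R) alcohol as in 4,4-disubstituted 3-oxo terpenoids.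

Step 11
Reactants: 19 (1S,2R,4aS,5R,8aS)-5-[2-(furan-3-yl)ethyl]-1,4a-dimethyl-6-methylidene-1-({[tri(propan-2-yl)silyl]oxy}methyl)decahydronaphthalen-2-ol
Product: 21 (1S,2R,4aS,5R,8aS)-5-[2-(furan-3-yl)ethyl]-1,4a-dimethyl-6-methylidene-1-({[tri(propan-2-yl)silyl]oxy}methyl)decahydronaphthalen-2-yl (2Z)-2-methylbut-2-enoate, via lithium alkoxide 20 (not isolated)
Conditions: LiHMDS, THF, −78 °C; angelic anhydride, −78 → 0 °C
Reagents that add atoms: angelic anhydride C/C=C(/C)C(=O)OC(=O)/C(C)=C\C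
Why: O-Acylation of the lithium alkoxide 20 with the anhydride, without a nucleophilic amine catalyst, should avoid the addition–elimination pathway that isomerises angelate to tiglate; no stereocenter changes.

Step 12
Reactants: 21 (1S,2R,4aS,5R,8aS)-5-[2-(furan-3-yl)ethyl]-1,4a-dimethyl-6-methylidene-1-({[tri(propan-2-yl)silyl]oxy}methyl)decahydronaphthalen-2-yl (2Z)-2-methylbut-2-enoate
Product: 24 (1S,2R,4aS,5R,8aS)-5-[(3Z)-5-hydroxy-3-(hydroxymethyl)pent-3-en-1-yl]-1,4a-dimethyl-6-methylidene-1-({[tri(propan-2-yl)silyl]oxy}methyl)decahydronaphthalen-2-yl (2Z)-2-methylbut-2-enoate, via furan endoperoxide 22 (not isolated), via cis-enedial 23 (not isolated)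
Conditions: O2, hν, TPP (cat.), CH2Cl2, −78 °C; Me2S; then MeOH, CeCl3·7H2O, NaBH4, −78 → 0 °C
Reagents that add atoms: oxygen O=O
Why: Singlet-oxygen [4+2] cycloaddition to the furan, reductive opening of the endoperoxide and Luche reduction: the furan should react far faster than the 1,1-disubstituted alkene or the electron-poor angelate, and the Z geometry of C13=C14 is inherited from the ring.

Step 13
Reactants: 24 (1S,2R,4aS,5R,8aS)-5-[(3Z)-5-hydroxy-3-(hydroxymethyl)pent-3-en-1-yl]-1,4a-dimethyl-6-methylidene-1-({[tri(propan-2-yl)silyl]oxy}methyl)decahydronaphthalen-2-yl (2Z)-2-methylbut-2-enoate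
Product: 25 (1S,2R,4aS,5R,8aS)-5-[(3Z)-5-hydroxy-3-(hydroxymethyl)pent-3-en-1-yl]-1-(hydroxymethyl)-1,4a-dimethyl-6-methylidenedecahydronaphthalen-2-yl (2Z)-2-methylbut-2-enoate (CNP0237954.1)
Conditions: HF·pyridine, pyridine, THF, 0 °C → rt
Reagents that add atoms: none
Why: Fluoride-mediated desilylation under buffered, non-basic conditions should leave the allylic diol and the alkenes intact and avoid 1,3-migration of the angeloyl group from O3 to O19.

**Compound list**

1 | 2-methylcyclohex-2-en-1-one | CC1=CCCCC1=O | starting material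
2 | (1R)-2-methylcyclohex-2-en-1-ol | O[C@@H]1CCCC=C1C | intermediate
3 | (6R)-6-(1,1-diethoxypropoxy)-1-methylcyclohex-1-ene (mixed orthoester) | CCC(OCC)(OCC)O[C@@H]1CCCC=C1C | intermediate
4 | (6R)-6-[(1-ethoxyprop-1-en-1-yl)oxy]-1-methylcyclohex-1-ene (ketene acetal) | CC=C(OCC)O[C@@H]1CCCC=C1C | intermediate
5 | ethyl 2-[(1R)-2-methylcyclohex-2-en-1-yl]propanoate (both C4 epimers) | CCOC(=O)C(C)[C@H]1CCCC=C1C | intermediate
6 | ethyl 2-[(1R)-2-methyl-4-oxocyclohex-2-en-1-yl]propanoate (both C4 epimers) | CCOC(=O)C(C)[C@H]1CCC(=O)C=C1C | intermediate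
7 | 2-(furan-3-yl)ethan-1-ol | OCCc1ccoc1 | starting material
8 | 3-(2-iodoethyl)furan | ICCc1ccoc1 | intermediate
9 | lithium C8–C9 enolate of the vinyl adduct of 6 (vinyl trans to the C5 side chain) | [Li]OC1=C[C@](C)(C=C)[C@@H](C(C)C(=O)OCC)CC1 | intermediate
10 | ethyl 2-[(1R,2R,3S)-2-ethenyl-3-[2-(furan-3-yl)ethyl]-2-methyl-4-oxocyclohexyl]propanoate (both C4 epimers) | O=C1CC[C@H](C(C)C(=O)OCC)[C@@](C)(C=C)[C@@H]1CCc1ccoc1 | intermediate
11 | ethyl 2-[(1R,2R,3R)-2-ethenyl-3-[2-(furan-3-yl)ethyl]-2-methyl-4-methylidenecyclohexyl]propanoate (both C4 epimers) | C=C1CC[C@H](C(C)C(=O)OCC)[C@@](C)(C=C)[C@@H]1CCc1ccoc1 | intermediate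
12 | lithium ester enolate of 11 | C=C1CC[C@H](C(C)=C(O[Li])OCC)[C@@](C)(C=C)[C@@H]1CCc1ccoc1 | intermediate
13 | ethyl (2S)-2-[(1S,2S,3R)-2-ethenyl-3-[2-(furan-3-yl)ethyl]-2-methyl-4-methylidenecyclohexyl]-2-methyl-3-{[tri(propan-2-yl)silyl]oxy}propanoate | C=C1CC[C@H]([C@@](C)(CO[Si](C(C)C)(C(C)C)C(C)C)C(=O)OCC)[C@@](C)(C=C)[C@@H]1CCc1ccoc1 | intermediate
14 | C2 alkylzirconocene chloride from 13 (chlorobis(cyclopentadienyl)zirconium on C2) | C=C1CC[C@H]([C@@](C)(CO[Si](C(C)C)(C(C)C)C(C)C)C(=O)OCC)[C@@](C)(CC[Zr](Cl)(C2C=CC=C2)C2C=CC=C2)[C@@H]1CCc1ccoc1 | intermediate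
15 | ethyl (2S)-2-[(1S,2S,3R)-3-[2-(furan-3-yl)ethyl]-2-(2-iodoethyl)-2-methyl-4-methylidenecyclohexyl]-2-methyl-3-{[tri(propan-2-yl)silyl]oxy}propanoate | C=C1CC[C@H]([C@@](C)(CO[Si](C(C)C)(C(C)C)C(C)C)C(=O)OCC)[C@@](C)(CCI)[C@@H]1CCc1ccoc1 | intermediate
16 | C2 alkyllithium from 15 | C=C1CC[C@H]([C@@](C)(CO[Si](C(C)C)(C(C)C)C(C)C)C(=O)OCC)[C@@](C)(CC[Li])[C@@H]1CCc1ccoc1 | intermediate
17 | lithium hemiketal (C3 ethoxy alkoxide, ring A closed) | C=C1CC[C@H]2[C@@](C)(CCC(O[Li])(OCC)[C@]2(C)CO[Si](C(C)C)(C(C)C)C(C)C)[C@@H]1CCc1ccoc1 | intermediate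
18 | (1S,4aS,5R,8aS)-5-[2-(furan-3-yl)ethyl]-1,4a-dimethyl-6-methylidene-1-({[tri(propan-2-yl)silyl]oxy}methyl)octahydronaphthalen-2(1H)-one | C=C1CC[C@H]2[C@@](C)(CCC(=O)[C@]2(C)CO[Si](C(C)C)(C(C)C)C(C)C)[C@@H]1CCc1ccoc1 | intermediate
19 | (1S,2R,4aS,5R,8aS)-5-[2-(furan-3-yl)ethyl]-1,4a-dimethyl-6-methylidene-1-({[tri(propan-2-yl)silyl]oxy}methyl)decahydronaphthalen-2-ol | C=C1CC[C@H]2[C@@](C)(CC[C@@H](O)[C@]2(C)CO[Si](C(C)C)(C(C)C)C(C)C)[C@@H]1CCc1ccoc1 | intermediate
20 | lithium alkoxide of 19 | C=C1CC[C@H]2[C@@](C)(CC[C@@H](O[Li])[C@]2(C)CO[Si](C(C)C)(C(C)C)C(C)C)[C@@H]1CCc1ccoc1 | intermediate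
21 | (1S,2R,4aS,5R,8aS)-5-[2-(furan-3-yl)ethyl]-1,4a-dimethyl-6-methylidene-1-({[tri(propan-2-yl)silyl]oxy}methyl)decahydronaphthalen-2-yl (2Z)-2-methylbut-2-enoate | C=C1CC[C@H]2[C@@](C)(CC[C@@H](OC(=O)/C(C)=C\C)[C@]2(C)CO[Si](C(C)C)(C(C)C)C(C)C)[C@@H]1CCc1ccoc1 | intermediate
22 | furan endoperoxide of 21 (2,3,7-trioxabicyclo[2.2.1]hept-5-en-5-yl side chain; both facial isomers) | C=C1CC[C@H]2[C@@](C)(CC[C@@H](OC(=O)/C(C)=C\C)[C@]2(C)CO[Si](C(C)C)(C(C)C)C(C)C)[C@@H]1CCC1=CC2OOC1O2 | intermediate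
23 | cis-enedial ((Z)-2-substituted but-2-enedial side chain) | C=C1CC[C@H]2[C@@](C)(CC[C@@H](OC(=O)/C(C)=C\C)[C@]2(C)CO[Si](C(C)C)(C(C)C)C(C)C)[C@@H]1CC/C(=C/C=O)C=O | intermediate
24 | (1S,2R,4aS,5R,8aS)-5-[(3Z)-5-hydroxy-3-(hydroxymethyl)pent-3-en-1-yl]-1,4a-dimethyl-6-methylidene-1-({[tri(propan-2-yl)silyl]oxy}methyl)decahydronaphthalen-2-yl (2Z)-2-methylbut-2-enoate | C=C1CC[C@H]2[C@@](C)(CC[C@@H](OC(=O)/C(C)=C\C)[C@]2(C)CO[Si](C(C)C)(C(C)C)C(C)C)[C@@H]1CC/C(=C/CO)CO | intermediate
25 | (1S,2R,4aS,5R,8aS)-5-[(3Z)-5-hydroxy-3-(hydroxymethyl)pent-3-en-1-yl]-1-(hydroxymethyl)-1,4a-dimethyl-6-methylidenedecahydronaphthalen-2-yl (2Z)-2-methylbut-2-enoate | C=C1CC[C@H]2[C@@](C)(CC[C@@H](OC(=O)/C(C)=C\C)[C@]2(C)CO)[C@@H]1CC/C(=C/CO)CO | target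

**Step count.** Total: 13 steps. Longest linear sequence: 12 steps (1–3, 5–13).

**Steps most likely to fail, with fallbacks**

Step 5. The congested C9 enolate may be alkylated too slowly by the unactivated primary iodide, so that proton transfer, polyalkylation or O-alkylation take over; the conjugate addition itself may also be sluggish without a silyl chloride. The fallback sets out from 6 and 8 and returns at 10. Enone 6 is iodinated at C9 (I2, pyridine, CH2Cl2) to the α-iodoenone F1. Iodide 8 is treated with t-BuLi and then B-methoxy-9-BBN to give the lithium alkylborate F2. B-Alkyl Suzuki–Miyaura coupling of F1 with F2 (PdCl2(dppf), K3PO4, DMF) gives the 9-alkylated enone F3. Lithium divinylcuprate with BF3·OEt2 then adds vinyl to C10 of F3 anti to the C5 substituent, and protonation with ethoxide equilibration gives 10.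

Step 7. Facial discrimination in the quaternisation at C4 rests on acyclic (allylic-strain) control and may be insufficient, and enolisation of the congested ester may be incomplete. The fallback sets out from 11 and returns at 18; it builds C4 on the closed ring instead. Hydrozirconation–iodination of 11 gives the iodo ester F4, and t-BuLi cycloacylation gives the 4-methyl-3-ketone F5. Kinetic enolisation (LDA, TMSCl) gives the Δ2 silyl enol ether F6, and Saegusa oxidation (Pd(OAc)2, MeCN) gives the Δ1-enone F7. F7 can only be deprotonated at C4; LDA and iPr3SiOCH2Cl should then alkylate anti to the axial C10 methyl to give the enone F8 (CH2OSi equatorial, CH3 axial). Conjugate reduction of F8 with Stryker's reagent returns 18.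

Step 12. The endoperoxide may rearrange to hydroxybutenolides, the cis-enedial may isomerise or cyclise before it is reduced, and borohydride may promote acyl migration. The fallback sets out from 19 and returns at 25; it unmasks the side chain before acylation through a stable lactone. Photooxygenation of 19 with iPr2NEt (O2, hν, rose bengal, CH2Cl2, −78 °C) gives the γ-hydroxybutenolide F9. NaBH4 gives the butenolide F10, and DIBAL-H reduces it to the triol F11, whose Z geometry is fixed by the former ring. TBSCl and imidazole silylate the two primary allylic hydroxyls selectively to give the bis-silyl ether F12. LiHMDS and angelic anhydride give the angelate F13, and HF·pyridine removes all three silyl groups to give 25.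

Further compounds
F1 | step 5 | ethyl 2-[(1R)-3-iodo-2-methyl-4-oxocyclohex-2-en-1-yl]propanoate | CCOC(=O)C(C)[C@H]1CCC(=O)C(I)=C1C
F2 | step 5 | lithium 9-[2-(furan-3-yl)ethyl]-9-methoxy-9-boranuidabicyclo[3.3.1]nonane | [Li+].CO[B-]1(CCc2ccoc2)C2CCCC1CCC2
F3 | step 5 | ethyl 2-[(1R)-3-[2-(furan-3-yl)ethyl]-2-methyl-4-oxocyclohex-2-en-1-yl]propanoate | CCOC(=O)C(C)[C@H]1CCC(=O)C(CCc2ccoc2)=C1C
F4 | step 7 | ethyl 2-[(1R,2R,3R)-3-[2-(furan-3-yl)ethyl]-2-(2-iodoethyl)-2-methyl-4-methylidenecyclohexyl]propanoate (both C4 epimers) | C=C1CC[C@H](C(C)C(=O)OCC)[C@@](C)(CCI)[C@@H]1CCc1ccoc1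
F5 | step 7 | (4aR,5R,8aR)-5-[2-(furan-3-yl)ethyl]-1,4a-dimethyl-6-methylideneoctahydronaphthalen-2(1H)-one (C4 epimers) | C=C1CC[C@H]2[C@@](C)(CCC(=O)C2C)[C@@H]1CCc1ccoc1
F6 | step 7 | Δ2 trimethylsilyl enol ether of F5 | C=C1CC[C@H]2[C@@](C)(CC=C(O[Si](C)(C)C)C2C)[C@@H]1CCc1ccoc1
F7 | step 7 | Δ1-enone: 5-[2-(furan-3-yl)ethyl]-1,4a-dimethyl-6-methylidene-4a,5,6,7,8,8a-hexahydronaphthalen-2(1H)-one | C=C1CC[C@H]2[C@@](C)(C=CC(=O)C2C)[C@@H]1CCc1ccoc1
F8 | step 7 | Δ1-enone with quaternary C4 (CH3 axial and CH2OSi(iPr)3 equatorial) | C=C1CC[C@H]2[C@@](C)(C=CC(=O)[C@]2(C)CO[Si](C(C)C)(C(C)C)C(C)C)[C@@H]1CCc1ccoc1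
F9 | step 12 | γ-hydroxybutenolide from 19 (5-hydroxy-5H-furan-2-on-4-yl side chain) | C=C1CC[C@H]2[C@@](C)(CC[C@@H](O)[C@]2(C)CO[Si](C(C)C)(C(C)C)C(C)C)[C@@H]1CCC1=CC(=O)OC1O
F10 | step 12 | butenolide from F9 (5H-furan-2-on-4-yl side chain) | C=C1CC[C@H]2[C@@](C)(CC[C@@H](O)[C@]2(C)CO[Si](C(C)C)(C(C)C)C(C)C)[C@@H]1CCC1=CC(=O)OC1
F11 | step 12 | triol: 3-hydroxy (Z)-enediol with O19 silyl ether | C=C1CC[C@H]2[C@@](C)(CC[C@@H](O)[C@]2(C)CO[Si](C(C)C)(C(C)C)C(C)C)[C@@H]1CC/C(=C/CO)CO
F12 | step 12 | 15,16-bis(tert-butyldimethylsilyl) ether of F11 | C=C1CC[C@H]2[C@@](C)(CC[C@@H](O)[C@]2(C)CO[Si](C(C)C)(C(C)C)C(C)C)[C@@H]1CC/C(=C/CO[Si](C)(C)C(C)(C)C)CO[Si](C)(C)C(C)(C)C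
F13 | step 12 | 3-O-angelate of F12 | C=C1CC[C@H]2[C@@](C)(CC[C@@H](OC(=O)/C(C)=C\C)[C@]2(C)CO[Si](C(C)C)(C(C)C)C(C)C)[C@@H]1CC/C(=C/CO[Si](C)(C)C(C)(C)C)CO[Si](C)(C)C(C)(C)C
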